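The dienone ring is disconnected at its C2=C3 double bond and at the C5–OMe bond. The ring is a vinylogous ester (C5(OMe)=C6–C1=O) cross-conjugated with an enone whose β-carbon C3 sits on the quaternary, non-enolisable C4; C3 can therefore be a formyl group and C5≡C6–C1(=O)–C2H2–allyl an ynone, both on C4 of an acyclic precursor. In one operation methoxide adds to the ynone (C5–OMe), the C2 enolate closes the six-membered ring on the C3 aldehyde and water is lost, which gives the target. C8 and C4 are set earlier by an Evans aldol and a chelation-controlled ethynylation steered by a temporary C7 hydroxyl group.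

Key step: step 9

Remark: C1–C6 are the dienone ring atoms (C1 carbonyl carbon, C2 allyl-bearing carbon, C4 quaternary carbon, C5 methoxy-bearing sp2 carbon), C8 is the side-chain CH(CH3) and C7 the benzylic carbon; vinylmagnesium bromide, ethynylmagnesium bromide and pent-4-enoyl chloride are taken as commercial.

Step 1
Reactants: 1 (R)-4-benzyl-3-propionyloxazolidin-2-one; 2 3,4-dimethoxybenzaldehyde
Product: 4 (R)-4-benzyl-3-[(2R,3R)-3-(3,4-dimethoxyphenyl)-3-hydroxy-2-methylpropanoyl]oxazolidin-2-one, via boron Z-enolate 3 (not isolated)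
Conditions: Bu2BOTf, i-Pr2NEt, CH2Cl2, 0 °C; 2, −78 to 0 °C; then pH 7 buffer, MeOH, H2O2, 0 °C
Reagents that add atoms: none
Why: Evans syn-aldol reaction, in which the dibutylboron Z-enolate 3 should react through a closed Zimmerman–Traxler chair whose open face is fixed by the benzyl group of the auxiliary, so that C8 (R) and the temporary carbinol centre C7 (R) are set together.

Step 2
Reactants: 4
Product: 5 (2R,3R)-3-(3,4-dimethoxyphenyl)-3-hydroxy-N-methoxy-N,2-dimethylpropanamide
Conditions: MeNH(OMe)·HCl, AlMe3, CH2Cl2, −15 to 0 °C; aq. HCl work-up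
Reagents that add atoms: N,O-dimethylhydroxylamine hydrochloride, CNOC.Cl
Why: Weinreb amide formation by aluminium amide transamination, which the free β-hydroxyl group assists and which should release the auxiliary without touching C7 or C8.

Step 3
Reactants: 5
Product: 6 (4R,5R)-5-(3,4-dimethoxyphenyl)-5-hydroxy-4-methylpent-1-en-3-one
Conditions: CH2=CHMgBr (3 equiv), THF, −78 to 0 °C; inverse quench into cold 1 M HCl
Reagents that add atoms: vinylmagnesium bromide, C=C[Mg]Br
Why: Weinreb ketone synthesis, in which the chelated tetrahedral intermediate should survive until the acidic quench, so that the Grignard reagent adds only once and the liberated amine is protonated before it can add to the enone.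

Step 4
Reactants: 6
Product: 7 (3R,4R,5R)-5-(3,4-dimethoxyphenyl)-3-ethynyl-4-methylpent-1-ene-3,5-diol
Conditions: HC≡CMgBr (4 equiv), THF–CH2Cl2, −78 to −30 °C; aq. NH4Cl
Reagents that add atoms: ethynylmagnesium bromide, C#C[Mg]Br
Why: Chelation-controlled 1,2-addition (Cram-chelate type), in which the magnesium alkoxide of the C7 hydroxyl group should hold the ketone in a six-membered chelate with the aryl group equatorial and the C8 methyl group axial, so that the alkynyl Grignard reagent adds to the face anti to that methyl group and sets C4 with ethynyl anti and vinyl syn to it.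

Step 5
Reactants: 7
Product: 8 4-[(1R,2R,3R)-3-ethynyl-1,3-dimethoxy-2-methylpent-4-en-1-yl]-1,2-dimethoxybenzene
Conditions: NaH (2.3 equiv), MeI, THF–DMF, 0 °C to rt
Reagents that add atoms: iodomethane, CI
Why: Williamson ether synthesis, in which NaH should form both alkoxides in preference to the acetylide (the O–H bonds are far more acidic than the alkyne C–H) and MeI methylates them, the C7 methyl ether serving only as the leaving group of the next step.

Step 6
Reactants: 8
Product: 9 4-[(2R,3R)-3-ethynyl-3-methoxy-2-methylpent-4-en-1-yl]-1,2-dimethoxybenzene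
Conditions: Et3SiH (4 equiv), CF3CO2H, CH2Cl2, −20 to 0 °C
Reagents that add atoms: none
Why: Ionic hydrogenation, in which the acid should ionise only the 3,4-dimethoxybenzylic C7 ether (its cation is far better stabilised than one at the tertiary propargylic C4) and hydride transfer from excess Et3SiH in the non-basic medium should outrun loss of the C8 proton, so that the temporary C7 centre is erased while C4 and C8 keep their configuration.

Step 7
Reactants: 9
Product: 11 (2R,3R)-4-(3,4-dimethoxyphenyl)-2-ethynyl-2-methoxy-3-methylbutanal, via vicinal diol 10 (not isolated)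
Conditions: OsO4 (cat.), NaIO4, 2,6-lutidine, dioxane–H2O, rt
Reagents that add atoms: osmium tetroxide, O=[Os](=O)(=O)=O; sodium periodate, [Na+].[O-]I(=O)(=O)=O
Why: Lemieux–Johnson oxidation, in which OsO4 should dihydroxylate the only alkene (alkyne and arene react far more slowly) and NaIO4 cleave the diol 10 to an aldehyde that has no α-hydrogen, so C4 cannot epimerise.

Step 8
Reactants: 11; 12 pent-4-enoyl chloride
Product: 13 (2R)-2-[(2R)-1-(3,4-dimethoxyphenyl)propan-2-yl]-2-methoxy-5-oxonon-8-en-3-ynal
Conditions: PdCl2(PPh3)2 (cat.), CuI (cat.), Et3N, THF, rt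
Reagents that add atoms: none
Why: Acyl Sonogashira coupling, in which the copper acetylide formed with CuI and Et3N should transmetalate to the acylpalladium chloride derived from 12 and give the ynone without a strong base, so that the non-enolisable aldehyde is tolerated.

Step 9
Reactants: 13
Product: 16 target, via β-methoxy enone aldehyde 14 (not isolated), via cyclic aldol 15 (not isolated)
Conditions: NaOMe (0.3 equiv), MeOH, 0 °C to rt; aq. NH4Cl
Reagents that add atoms: methanol, CO; sodium methoxide, [Na+].[O-]C
Why: Methoxide should add to the β-carbon C5 of the ynone and the allenolate be protonated to the β-methoxy enone 14, whose double-bond isomers interconvert by reversible methoxide addition; in the isomer with C4 and C1 cis, C2 is deprotonated and the enolate attacks the C3 aldehyde to give 15, which loses water by an E1cB pathway. The closest known reaction type is the base-mediated intramolecular aldol condensation that ends a Robinson annulation, here preceded by an oxa-Michael addition to an ynone. The ring is closed in the 6-(enolexo)-exo-trig mode with formation of the C2–C3 bond. No stereocentre of the target is formed: the two transient centres at C2 and C3 of 15 vanish on dehydration, and C4 (quaternary) and C8 (not acidic) are not touched. The step needs methoxide addition at C5 and enolisation at C2 only; conjugation with the C1 carbonyl secures the first, and the second follows because C6 is vinylic, C4 is quaternary and the aldehyde has no α-hydrogen.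

Compound list
1 | (R)-4-benzyl-3-propionyloxazolidin-2-one | CCC(=O)N1[C@H](Cc2ccccc2)COC1=O | starting material
2 | 3,4-dimethoxybenzaldehyde | COc1ccc(C=O)cc1OC | starting material
3 | (R)-4-benzyl-3-[(1Z)-1-(dibutylboranyloxy)prop-1-en-1-yl]oxazolidin-2-one (boron Z-enolate of 1) | C/C=C(\OB(CCCC)CCCC)N1[C@H](Cc2ccccc2)COC1=O | intermediate
4 | (R)-4-benzyl-3-[(2R,3R)-3-(3,4-dimethoxyphenyl)-3-hydroxy-2-methylpropanoyl]oxazolidin-2-one | O=C(N1[C@H](Cc2ccccc2)COC1=O)[C@H](C)[C@@H](O)c1ccc(OC)c(OC)c1 | intermediate
5 | (2R,3R)-3-(3,4-dimethoxyphenyl)-3-hydroxy-N-methoxy-N,2-dimethylpropanamide | CON(C)C(=O)[C@H](C)[C@@H](O)c1ccc(OC)c(OC)c1 | intermediate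
6 | (4R,5R)-5-(3,4-dimethoxyphenyl)-5-hydroxy-4-methylpent-1-en-3-one | C=CC(=O)[C@H](C)[C@@H](O)c1ccc(OC)c(OC)c1 | intermediate
7 | (3R,4R,5R)-5-(3,4-dimethoxyphenyl)-3-ethynyl-4-methylpent-1-ene-3,5-diol | C=C[C@@](O)([C@H](C)[C@@H](O)c1ccc(OC)c(OC)c1)C#C | intermediate
8 | 4-[(1R,2R,3R)-3-ethynyl-1,3-dimethoxy-2-methylpent-4-en-1-yl]-1,2-dimethoxybenzene | C=C[C@@](OC)([C@H](C)[C@@H](OC)c1ccc(OC)c(OC)c1)C#C | intermediate
9 | 4-[(2R,3R)-3-ethynyl-3-methoxy-2-methylpent-4-en-1-yl]-1,2-dimethoxybenzene | C=C[C@@](OC)([C@H](C)Cc1ccc(OC)c(OC)c1)C#C | intermediate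
10 | (3R,4R)-5-(3,4-dimethoxyphenyl)-3-ethynyl-3-methoxy-4-methylpentane-1,2-diol (both C2 epimers) | OCC(O)[C@@](OC)([C@H](C)Cc1ccc(OC)c(OC)c1)C#C | intermediate
11 | (2R,3R)-4-(3,4-dimethoxyphenyl)-2-ethynyl-2-methoxy-3-methylbutanal | O=C[C@@](OC)([C@H](C)Cc1ccc(OC)c(OC)c1)C#C | intermediate
12 | pent-4-enoyl chloride | C=CCCC(Cl)=O | starting material
13 | (2R)-2-[(2R)-1-(3,4-dimethoxyphenyl)propan-2-yl]-2-methoxy-5-oxonon-8-en-3-ynal | O=C[C@@](OC)([C@H](C)Cc1ccc(OC)c(OC)c1)C#CC(=O)CCC=C | intermediate
14 | (2R,3E)-2-[(2R)-1-(3,4-dimethoxyphenyl)propan-2-yl]-2,3-dimethoxy-5-oxonona-3,8-dienal | O=C[C@@](OC)([C@H](C)Cc1ccc(OC)c(OC)c1)/C(OC)=C\C(=O)CCC=C | intermediate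
15 | (4S)-4-[(2R)-1-(3,4-dimethoxyphenyl)propan-2-yl]-5-hydroxy-3,4-dimethoxy-6-(prop-2-en-1-yl)cyclohex-2-en-1-one (epimers at C5 and C6) | C=CCC1C(O)[C@@](OC)([C@H](C)Cc2ccc(OC)c(OC)c2)C(OC)=CC1=O | intermediate
16 | (4S)-4-[(2R)-1-(3,4-dimethoxyphenyl)propan-2-yl]-4,5-dimethoxy-2-(prop-2-en-1-yl)cyclohexa-2,5-dien-1-one | C=CCC1=C[C@@](OC)([C@H](C)Cc2ccc(OC)c(OC)c2)C(OC)=CC1=O | target

Total step count: 9. Longest linear sequence: 9 steps (1 to 16).

Steps most likely to fail

Step 9. Methoxide may cleave the formyl group from C4 (retro-Claisen deformylation through the hemiacetal anion) before the ring closes, and prolonged base may move the allyl double bond into conjugation. The fallback replaces the aldol condensation by an intramolecular Horner–Wadsworth–Emmons olefination; it sets out from 11 and comes back at 16. Aldehyde 11 would be coupled under the PdCl2(PPh3)2/CuI/Et3N conditions of step 8 with 2-(diethoxyphosphoryl)pent-4-enoyl chloride (CCOP(=O)(OCC)C(CC=C)C(Cl)=O) to give the ynone ketophosphonate aldehyde F1. PMe3-catalysed addition of MeOH in CH2Cl2, without free alkoxide, should give the β-methoxy enone ketophosphonate F2. LiCl and DBU in MeCN should then close the ring by olefination of the C3 aldehyde and give 16 directly.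

Step 6. The benzylic cation may lose the C8 proton and be re-protonated (erosion of the C8 configuration), the tertiary propargylic ether may ionise, or the C4–C8 bond may fragment. The fallback is a radical Barton–McCombie deoxygenation that avoids any cation; it sets out from 7 and comes back at 9. The secondary benzylic hydroxyl group of 7 would be acylated selectively with PhOC(S)Cl, pyridine and DMAP to give the phenyl thionocarbonate F3. Bu3SnH and AIBN in toluene at 80 °C, with the hydride added slowly, should give the tertiary alcohol F4 through the benzylic radical. NaH and MeI should then methylate the tertiary hydroxyl group to give 9.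

Step 4. The chelated addition may show poor facial selectivity, and the basic Grignard reagent may enolise the ketone at C8 or trigger oxa-Michael closure of the hydroxy enone. The fallback reverses the order of the two nucleophiles and uses Felkin–Anh instead of chelation control; it sets out from 5 and comes back at 7. Amide 5 would be silylated with TBSOTf and 2,6-lutidine to the silyl ether F5, and LiC≡CSiMe3 should give the ynone F6. CH2=CHMgBr in THF should add anti to the large silyloxybenzyl substituent at C8 and give the tertiary alcohol F7 with the same C4 configuration as in the main route. Bu4NF should remove both silyl groups to give 7.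

Further compounds
F1 | step 9 | diethyl {(8R)-8-[(2R)-1-(3,4-dimethoxyphenyl)propan-2-yl]-8-methoxy-5,9-dioxonon-1-en-6-yn-4-yl}phosphonate | O=C[C@@](OC)([C@H](C)Cc1ccc(OC)c(OC)c1)C#CC(=O)C(CC=C)P(=O)(OCC)OCC
F2 | step 9 | diethyl {(6E,8R)-8-[(2R)-1-(3,4-dimethoxyphenyl)propan-2-yl]-7,8-dimethoxy-5,9-dioxonona-1,6-dien-4-yl}phosphonate | O=C[C@@](OC)([C@H](C)Cc1ccc(OC)c(OC)c1)/C(OC)=C\C(=O)C(CC=C)P(=O)(OCC)OCC
F3 | step 6 | O-[(1R,2R,3R)-1-(3,4-dimethoxyphenyl)-3-ethynyl-3-hydroxy-2-methylpent-4-en-1-yl] O-phenyl carbonothioate | C=C[C@@](O)([C@H](C)[C@@H](OC(=S)Oc1ccccc1)c1ccc(OC)c(OC)c1)C#C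
F4 | step 6 | (3R,4R)-5-(3,4-dimethoxyphenyl)-3-ethynyl-4-methylpent-1-en-3-ol | C=C[C@@](O)([C@H](C)Cc1ccc(OC)c(OC)c1)C#C
F5 | step 4 | (2R,3R)-3-[(tert-butyldimethylsilyl)oxy]-3-(3,4-dimethoxyphenyl)-N-methoxy-N,2-dimethylpropanamide | CON(C)C(=O)[C@H](C)[C@@H](O[Si](C)(C)C(C)(C)C)c1ccc(OC)c(OC)c1
F6 | step 4 | (4R,5R)-5-[(tert-butyldimethylsilyl)oxy]-5-(3,4-dimethoxyphenyl)-4-methyl-1-(trimethylsilyl)pent-1-yn-3-one | C[Si](C)(C)C#CC(=O)[C@H](C)[C@@H](O[Si](C)(C)C(C)(C)C)c1ccc(OC)c(OC)c1
F7 | step 4 | (3R,4R,5R)-5-[(tert-butyldimethylsilyl)oxy]-5-(3,4-dimethoxyphenyl)-4-methyl-3-[(trimethylsilyl)ethynyl]pent-1-en-3-ol | C=C[C@@](O)([C@H](C)[C@@H](O[Si](C)(C)C(C)(C)C)c1ccc(OC)c(OC)c1)C#C[Si](C)(C)C
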